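**Retrosynthetic overview**

1. Feature: ring B carries the C8 ketone directly beside the C9 enol carbon and the ring-fusion carbon C5 is quaternary, so C8, C9, C10, C5, C4 and C3 map onto a 3,3-dimethoxy-5,6-dimethylbicyclo[2.2.2]oct-5-en-2-one made by dearomatizing 2-methoxy-4,5-dimethylphenol.
2. Key disconnection: C5–C6 is formed while C3–C8 breaks in an anionic oxy-Cope shift of vinyl carbinol 12; ring A is the cyclohexene already present in the bicycle, ring B closes in this step.
3. Bicycle: Diels–Alder reaction of the masked o-benzoquinone with phenyl vinyl sulfone (ethylene equivalent), then vinyl addition, desulfonylation and resolution.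
4. After the shift, C10 is made trigonal (C9=C10 methyl enol ether) before C3=C4 is hydroborated, because in the cis-fused ketal the face anti to the C5 methyl is the concave one; C7=C11 comes from an acetone aldol, and acid then releases the diosphenol.
5. Last bond: the C3–O ester, from acid 34 (Z-enoate by cuprate addition to an ynoate) and the silyl-protected diosphenol 24.

Key step: step 8

**Remarks**

- Numbering: decalins are numbered as eremophilanes (ring A = C1–C5, C10; ring B = C5–C10; methyl groups on C4 and C5; C11 on C7). Bicycles carry bicyclo[2.2.2]octene numbers (C2 carbinol/ketone, C3 ketal, C5=C6 alkene, C7–C8 ethano bridge).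
- Assumption: the enantiomers of 11 are taken to separate on a chiral stationary phase; the (1R,2R,4S) enantiomer would be identified by vibrational circular dichroism before it is carried on.
- C7 in 18–21 and C8 in 20 are expected as epimer mixtures; both centres become trigonal later, so the mixtures are carried on.

**Route**

Step 1
Reactants: 1 3,4-dimethylphenol
Product: 2 2-hydroxy-4,5-dimethylbenzaldehyde
Conditions: MgCl2, Et3N, (CH2O)n, MeCN, reflux
Reagents that add atoms: paraformaldehyde (formaldehyde), C=O
Why: Magnesium-phenoxide-directed ortho-formylation (Casnati–Skattebøl) delivers CHO only ortho to OH, and the ortho site flanked by the C3 methyl is the more hindered one, so C6 should react.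

Step 2
Reactants: 2 2-hydroxy-4,5-dimethylbenzaldehyde
Product: 3 2-methoxy-4,5-dimethylbenzaldehyde
Conditions: MeI, K2CO3, DMF, rt
Reagents that add atoms: iodomethane, CI
Why: Williamson O-methylation of the phenoxide, which is the only nucleophilic site.

Step 3
Reactants: 3 2-methoxy-4,5-dimethylbenzaldehyde
Product: 5 2-methoxy-4,5-dimethylphenol, via 2-methoxy-4,5-dimethylphenyl formate 4 (not isolated)
Conditions: mCPBA, CH2Cl2, 0 °C → rt; then K2CO3 (cat.), MeOH, rt
Reagents that add atoms: 3-chloroperbenzoic acid, OOC(=O)c1cccc(Cl)c1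
Why: Baeyer–Villiger (Dakin-type) oxidation in which the electron-rich aryl group migrates to give the formate, which is methanolysed in the same flask.

Step 4
Reactants: 5 2-methoxy-4,5-dimethylphenol; 6 phenyl vinyl sulfone
Product: 8 rac-3,3-dimethoxy-5,6-dimethyl-7-(phenylsulfonyl)bicyclo[2.2.2]oct-5-en-2-one (sulfone isomers carried on together), via 6,6-dimethoxy-3,4-dimethylcyclohexa-2,4-dien-1-one 7 (not isolated)
Conditions: PhI(OAc)2, MeOH, 6 (5 equiv), 50 °C, slow addition of 5
Reagents that add atoms: methanol, CO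
Why: Oxidative dearomatization in methanol gives the ortho-quinone monoketal, which is trapped in situ by Diels–Alder reaction with the vinyl sulfone as an ethylene equivalent; the two ring methyls sit on the inner diene carbons, which should slow self-dimerization, and the position and configuration of the sulfonyl group do not matter because it is removed in step 6.

Step 5
Reactants: 8 rac-3,3-dimethoxy-5,6-dimethyl-7-(phenylsulfonyl)bicyclo[2.2.2]oct-5-en-2-one; 9 vinylmagnesium bromide
Product: 10 rac-2-ethenyl-3,3-dimethoxy-5,6-dimethyl-7-(phenylsulfonyl)bicyclo[2.2.2]oct-5-en-2-ol (vinyl syn to the C5=C6 bridge)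
Conditions: CeCl3, THF, −78 °C; 9; −78 → 0 °C; sat. NH4Cl
Reagents that add atoms: none
Why: Cerium-mediated Grignard 1,2-addition to the hindered ketone should occur from the face flanked by the sp2 C5=C6 bridge, which carries no inward C–H bonds unlike the ethano bridge, so C2 is set with the vinyl group syn to the alkene as the sigmatropic shift requires.

Step 6
Reactants: 10 rac-2-ethenyl-3,3-dimethoxy-5,6-dimethyl-7-(phenylsulfonyl)bicyclo[2.2.2]oct-5-en-2-ol
Product: 11 rac-(1R*,2R*,4S*)-2-ethenyl-3,3-dimethoxy-5,6-dimethylbicyclo[2.2.2]oct-5-en-2-ol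
Conditions: Na(Hg) (6% Na), Na2HPO4, MeOH/THF, −20 °C → rt
Reagents that add atoms: none
Why: Reductive desulfonylation by electron transfer cleaves the C–S bond and methanol protonates the carbanion; the ketone is already converted to the carbinol, so nothing else is reducible, and all sulfone isomers converge on one racemate.

Step 7
Reactants: 11 rac-(1R*,2R*,4S*)-2-ethenyl-3,3-dimethoxy-5,6-dimethylbicyclo[2.2.2]oct-5-en-2-ol
Product: 12 (1R,2R,4S)-2-ethenyl-3,3-dimethoxy-5,6-dimethylbicyclo[2.2.2]oct-5-en-2-ol
Conditions: preparative SFC, amylose tris(3,5-dimethylphenylcarbamate) phase, CO2/i-PrOH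
Reagents that add atoms: none
Why: Resolution by chromatography on a chiral stationary phase separates the enantiomers through diastereomeric adsorption; no bond is changed, and the (1R,2R,4S) enantiomer carries the bridgehead configuration that becomes C5 of the target.

Step 8
Reactants: 12 (1R,2R,4S)-2-ethenyl-3,3-dimethoxy-5,6-dimethylbicyclo[2.2.2]oct-5-en-2-ol
Product: 14 (4aS,8aS)-1,1-dimethoxy-4a,5-dimethyl-3,4,4a,7,8,8a-hexahydronaphthalen-2(1H)-one (cis-fused; eremophilane numbering 9,9-dimethoxy-Δ3-8-one), via potassium enolate 13 (not isolated)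
Conditions: KH, 18-crown-6, THF, 0 °C → rt (50 °C if needed); AcOH, −78 °C
Reagents that add atoms: none
Why: KH with 18-crown-6 gives a dissociated potassium alkoxide, and the 1,5-diene CH2=CH–C2–C1–C6=C5 of the bicycle undergoes an anionic oxy-Cope [3,3] shift in which the vinyl terminus bonds to C5 (decalin C5–C6) while C1–C2 (decalin C3–C8) breaks, giving enolate 13 and, after cold protonation, ketone 14. The closest known reaction type is the alkoxide-accelerated oxy-Cope rearrangement of 2-vinylbicyclo[2.2.2]oct-5-en-2-ols to cis-fused octalones. Ring B closes as a six-membered carbocycle through the boat-shaped six-centre transition state that the bicycle enforces (a sigmatropic ring reorganization, not a polar cyclization), and ring A is the former cyclohexene of the bicycle. The quaternary C5 is set by suprafacial bond formation on the face of the C5=C6 π bond that looks at the C2–C3 bridge, so its configuration is transferred from the resolved bridgeheads, while C10 keeps its bridgehead configuration, which makes the fusion cis. The step needs the [3,3] path to win over alkoxide fragmentation or a [1,3] shift and needs the vinyl group syn to the alkene bridge; the latter is fixed in step 5, and the naked alkoxide should make the concerted shift fast even onto a tetrasubstituted alkene.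

Step 9
Reactants: 14 (4aS,8aS)-1,1-dimethoxy-4a,5-dimethyl-3,4,4a,7,8,8a-hexahydronaphthalen-2(1H)-one
Product: 15 (4aR)-1-methoxy-4a,5-dimethyl-4,4a,7,8-tetrahydronaphthalen-2(3H)-one (eremophilane numbering 9-methoxy-Δ3,Δ9(10)-8-one)
Conditions: (±)-camphorsulfonic acid (cat.), toluene, 90 °C, 5 Å molecular sieves
Reagents that add atoms: none
Why: Acid-catalysed elimination of methanol from the α-keto ketal can only remove the C10 hydrogen, so the 2-methoxy enone forms regiospecifically; this makes C10 trigonal, which places the C5 methyl pseudoaxial on ring A ahead of step 11.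

Step 10
Reactants: 15 (4aR)-1-methoxy-4a,5-dimethyl-4,4a,7,8-tetrahydronaphthalen-2(3H)-one; 16 acetone
Product: 18 (5R)-11-hydroxy-9-methoxyeremophila-3,9-dien-8-one (C7 epimers), via lithium enolate 17 (not isolated)
Conditions: LiN(i-Pr)2, THF, −78 °C; 16, −78 °C; AcOH, −78 °C
Reagents that add atoms: none
Why: Kinetic α′-deprotonation at C7, the only α-methylene of the enone, followed by aldol addition to acetone and a cold quench to prevent retro-aldol; the new C7 centre is of no consequence.

Step 11
Reactants: 18 (5R)-11-hydroxy-9-methoxyeremophila-3,9-dien-8-one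
Product: 20 (3R,4R,5R)-9-methoxyeremophil-9-ene-3,8,11-triol (C7 and C8 epimers), via alkylborane 19 (not isolated)
Conditions: BH3·THF (4 equiv), THF, 0 °C → rt; NaOH, H2O2, 0 °C
Reagents that add atoms: hydrogen peroxide, OO
Why: Hydroboration–oxidation adds H and OH syn across C3=C4 with boron on the less substituted C3 and from the face anti to the pseudoaxial C5 methyl, setting C3 (oxygen anti to the C5 methyl) and C4 (methyl syn to it) in one event; the C8 ketone is reduced at the same time through the C11 alkoxyborane, which serves as its temporary mask, and the tetrasubstituted C9=C10 enol ether next to quaternary C5 should be too hindered to react.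

Step 12
Reactants: 20 (3R,4R,5R)-9-methoxyeremophil-9-ene-3,8,11-triol
Product: 21 (3R,4R,5R)-3,11-dihydroxy-9-methoxyeremophil-9-en-8-one (C7 epimers)
Conditions: MnO2, CH2Cl2, rt
Reagents that add atoms: none
Why: Allylic oxidation with MnO2 returns only the allylic C8 carbinol to the enone and leaves the saturated secondary C3 alcohol and the tertiary C11 alcohol untouched.

Step 13
Reactants: 21 (3R,4R,5R)-3,11-dihydroxy-9-methoxyeremophil-9-en-8-one
Product: 23 (3R,4R,5R)-3,9-dihydroxyeremophila-7(11),9-dien-8-one, via methoxy dienone alcohol 22 (not isolated)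
Conditions: 3 M HCl, THF, 60 °C
Reagents that add atoms: water, O
Why: Acid-catalysed dehydration of the tertiary aldol gives the conjugated isopropylidene ketone, and acid hydrolysis of the methyl enol ether then gives the 8,9-dione, which can enolize only towards C10 and so appears as the diosphenol; no ester is present yet, so forcing acid is tolerated.

Step 14
Reactants: 23 (3R,4R,5R)-3,9-dihydroxyeremophila-7(11),9-dien-8-one
Product: 24 (3R,4R,5R)-9-(tert-butyldimethylsilyloxy)-3-hydroxyeremophila-7(11),9-dien-8-one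
Conditions: TBSCl (1.1 equiv), Et3N, CH2Cl2, 0 °C → rt
Reagents that add atoms: tert-butyldimethylsilyl chloride, CC(C)(C)[Si](C)(C)Cl
Why: Chemoselective O-silylation: the acidic enol hydroxyl is silylated through its conjugate base, whereas the neutral secondary C3 alcohol should not react without a nucleophilic catalyst.

Step 15
Reactants: 25 tert-butyldimethyl(prop-2-yn-1-yloxy)silane
Product: 27 tert-butyl 4-(tert-butyldimethylsilyloxy)but-2-ynoate, via lithium acetylide 26 (not isolated)
Conditions: n-BuLi, THF, −78 °C; Boc2O, −78 → 0 °C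
Reagents that add atoms: di-tert-butyl dicarbonate, CC(C)(C)OC(=O)OC(=O)OC(C)(C)C
Why: Acylation of the lithium acetylide with the dicarbonate gives the tert-butyl ynoate.

Step 16
Reactants: 27 tert-butyl 4-(tert-butyldimethylsilyloxy)but-2-ynoate
Product: 29 tert-butyl (Z)-4-(tert-butyldimethylsilyloxy)-3-methylbut-2-enoate, via alkenylcuprate 28 (not isolated)
Conditions: Me2CuLi (CuI, MeLi), THF, −78 °C; MeOH, −78 °C; NH4Cl aq.
Reagents that add atoms: lithium dimethylcuprate, [Li+].C[Cu-]C
Why: Conjugate addition (syn-carbocupration) of the cuprate to the ynoate places CH3 and Cu cis, and protonation of the alkenylcuprate at −78 °C with retention leaves CH2OSi cis to the ester, which is the Z geometry.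

Step 17
Reactants: 29 tert-butyl (Z)-4-(tert-butyldimethylsilyloxy)-3-methylbut-2-enoate
Product: 30 tert-butyl (Z)-4-hydroxy-3-methylbut-2-enoate
Conditions: HF·pyridine, pyridine, THF, 0 °C
Reagents that add atoms: none
Why: Fluoride-mediated cleavage of the silyl ether under buffered conditions; the bulky tert-butyl ester should hold back lactonization to the butenolide, and the alcohol is used at once.

Step 18
Reactants: 30 tert-butyl (Z)-4-hydroxy-3-methylbut-2-enoate; 31 angelic acid
Product: 33 tert-butyl (Z)-3-methyl-4-[(Z)-2-methylbut-2-enoyloxy]but-2-enoate, via mixed anhydride 32 (not isolated)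
Conditions: 31, 2,4,6-trichlorobenzoyl chloride, Et3N, toluene, rt; then 30, 50 °C
Reagents that add atoms: none
Why: Yamaguchi-type mixed-anhydride acylation of the primary alcohol, run without a nucleophilic catalyst so that the angelate should not isomerize to the tiglate; the alcohol is acylated and not activated, so the butenolide cannot form by ester participation.

Step 19
Reactants: 33 tert-butyl (Z)-3-methyl-4-[(Z)-2-methylbut-2-enoyloxy]but-2-enoate
Product: 34 (Z)-3-methyl-4-[(Z)-2-methylbut-2-enoyloxy]but-2-enoic acid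
Conditions: CF3CO2H, CH2Cl2, 0 °C → rt
Reagents that add atoms: none
Why: Acidolysis of the tert-butyl ester with loss of 2-methylpropene leaves the conjugated ester and both alkene geometries untouched.

Step 20
Reactants: 24 (3R,4R,5R)-9-(tert-butyldimethylsilyloxy)-3-hydroxyeremophila-7(11),9-dien-8-one; 34 (Z)-3-methyl-4-[(Z)-2-methylbut-2-enoyloxy]but-2-enoic acid
Product: 35 (3R,4R,5R)-9-(tert-butyldimethylsilyloxy)-3-{(Z)-3-methyl-4-[(Z)-2-methylbut-2-enoyloxy]but-2-enoyloxy}eremophila-7(11),9-dien-8-one
Conditions: EDC·HCl, DMAP, CH2Cl2, 0 °C → rt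
Reagents that add atoms: none
Why: Steglich esterification of the equatorial C3 alcohol proceeds with retention at C3; the β,β-disubstituted enoyl group resists conjugate addition of DMAP, so the Z geometry should hold, and the silyl enol ether is inert.

Step 21
Reactants: 35 (3R,4R,5R)-9-(tert-butyldimethylsilyloxy)-3-{(Z)-3-methyl-4-[(Z)-2-methylbut-2-enoyloxy]but-2-enoyloxy}eremophila-7(11),9-dien-8-one
Product: 36 (3R,4R,5R)-9-hydroxy-3-{(Z)-3-methyl-4-[(Z)-2-methylbut-2-enoyloxy]but-2-enoyloxy}eremophila-7(11),9-dien-8-one (CNP0228871.1)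
Conditions: HF·pyridine, pyridine, THF, 0 °C
Reagents that add atoms: none
Why: Fluoride-mediated desilylation of the silyl enol ether under buffered conditions releases the diosphenol without touching the two unsaturated esters.

**Compound list**

1 | 3,4-dimethylphenol | Cc1ccc(O)cc1C | starting material
2 | 2-hydroxy-4,5-dimethylbenzaldehyde | Cc1cc(O)c(C=O)cc1C | intermediate
3 | 2-methoxy-4,5-dimethylbenzaldehyde | COc1cc(C)c(C)cc1C=O | intermediate
4 | 2-methoxy-4,5-dimethylphenyl formate | COc1cc(C)c(C)cc1OC=O | intermediate (not isolated)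
5 | 2-methoxy-4,5-dimethylphenol | COc1cc(C)c(C)cc1O | intermediate
6 | phenyl vinyl sulfone | C=CS(=O)(=O)c1ccccc1 | starting material
7 | 6,6-dimethoxy-3,4-dimethylcyclohexa-2,4-dien-1-one | COC1(OC)C=C(C)C(C)=CC1=O | intermediate (not isolated)
8 | rac-3,3-dimethoxy-5,6-dimethyl-7-(phenylsulfonyl)bicyclo[2.2.2]oct-5-en-2-one (racemate drawn as the enantiomer that leads to 12; sulfonyl carbon unspecified) | O=C1C(OC)(OC)[C@H]2CC(S(=O)(=O)c3ccccc3)[C@@H]1C(C)=C2C | intermediate
9 | vinylmagnesium bromide | C=C[Mg]Br | starting material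
10 | rac-2-ethenyl-3,3-dimethoxy-5,6-dimethyl-7-(phenylsulfonyl)bicyclo[2.2.2]oct-5-en-2-ol, vinyl syn to the C5=C6 bridge (racemate drawn as the enantiomer that leads to 12) | C=C[C@]1(O)C(OC)(OC)[C@H]2CC(S(=O)(=O)c3ccccc3)[C@@H]1C(C)=C2C | intermediate
11 | rac-(1R*,2R*,4S*)-2-ethenyl-3,3-dimethoxy-5,6-dimethylbicyclo[2.2.2]oct-5-en-2-ol (both enantiomers) | C=C[C@]1(O)C(OC)(OC)[C@H]2CC[C@@H]1C(C)=C2C.C=C[C@@]1(O)C(OC)(OC)[C@@H]2CC[C@H]1C(C)=C2C | intermediate
12 | (1R,2R,4S)-2-ethenyl-3,3-dimethoxy-5,6-dimethylbicyclo[2.2.2]oct-5-en-2-ol | C=C[C@]1(O)C(OC)(OC)[C@H]2CC[C@@H]1C(C)=C2C | intermediate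
13 | potassium enolate of 14 (C7=C8 enolate, cis-fused) | COC1(OC)C([O-])=CC[C@]2(C)C(C)=CCC[C@H]12.[K+] | intermediate (not isolated)
14 | (4aS,8aS)-1,1-dimethoxy-4a,5-dimethyl-3,4,4a,7,8,8a-hexahydronaphthalen-2(1H)-one | COC1(OC)C(=O)CC[C@]2(C)C(C)=CCC[C@H]12 | intermediate
15 | (4aR)-1-methoxy-4a,5-dimethyl-4,4a,7,8-tetrahydronaphthalen-2(3H)-one | CC1=CCCC2=C(OC)C(=O)CC[C@]12C | intermediate
16 | acetone | CC(C)=O | starting material
17 | lithium C7=C8 enolate of 15 | CC1=CCCC2=C(OC)C(O[Li])=CC[C@]12C | intermediate (not isolated)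
18 | (5R)-11-hydroxy-9-methoxyeremophila-3,9-dien-8-one (C7 epimers) | CC1=CCCC2=C(OC)C(=O)C(C(C)(C)O)C[C@]12C | intermediate
19 | C3 alkylborane with C8,C11 cyclic borate (boron on C3 anti to the C5 methyl) | [BH2][C@@H]1CCC2=C(OC)C3OBOC(C)(C)C3C[C@]2(C)[C@H]1C | intermediate (not isolated)
20 | (3R,4R,5R)-9-methoxyeremophil-9-ene-3,8,11-triol (C7 and C8 epimers) | O[C@@H]1CCC2=C(OC)C(O)C(C(C)(C)O)C[C@]2(C)[C@H]1C | intermediate
21 | (3R,4R,5R)-3,11-dihydroxy-9-methoxyeremophil-9-en-8-one (C7 epimers) | O[C@@H]1CCC2=C(OC)C(=O)C(C(C)(C)O)C[C@]2(C)[C@H]1C | intermediate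
22 | (3R,4R,5R)-3-hydroxy-9-methoxyeremophila-7(11),9-dien-8-one | O[C@@H]1CCC2=C(OC)C(=O)C(=C(C)C)C[C@]2(C)[C@H]1C | intermediate (not isolated)
23 | (3R,4R,5R)-3,9-dihydroxyeremophila-7(11),9-dien-8-one | O[C@@H]1CCC2=C(O)C(=O)C(=C(C)C)C[C@]2(C)[C@H]1C | intermediate
24 | (3R,4R,5R)-9-(tert-butyldimethylsilyloxy)-3-hydroxyeremophila-7(11),9-dien-8-one | O[C@@H]1CCC2=C(O[Si](C)(C)C(C)(C)C)C(=O)C(=C(C)C)C[C@]2(C)[C@H]1C | intermediate
25 | tert-butyldimethyl(prop-2-yn-1-yloxy)silane | C#CCO[Si](C)(C)C(C)(C)C | starting material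
26 | lithium acetylide of 25 | [Li]C#CCO[Si](C)(C)C(C)(C)C | intermediate (not isolated)
27 | tert-butyl 4-(tert-butyldimethylsilyloxy)but-2-ynoate | CC(C)(C)OC(=O)C#CCO[Si](C)(C)C(C)(C)C | intermediate
28 | lithium alkenyl(methyl)cuprate from 27 (Cu on C2, cis to the C3 methyl) | [Li+].C[Cu-]/C(C(=O)OC(C)(C)C)=C(\C)CO[Si](C)(C)C(C)(C)C | intermediate (not isolated)
29 | tert-butyl (Z)-4-(tert-butyldimethylsilyloxy)-3-methylbut-2-enoate | CC(C)(C)OC(=O)/C=C(C)\CO[Si](C)(C)C(C)(C)C | intermediate
30 | tert-butyl (Z)-4-hydroxy-3-methylbut-2-enoate | CC(C)(C)OC(=O)/C=C(C)\CO | intermediate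
31 | angelic acid, (Z)-2-methylbut-2-enoic acid | C/C=C(/C)C(O)=O | starting material
32 | (Z)-2-methylbut-2-enoic 2,4,6-trichlorobenzoic anhydride | C/C=C(/C)C(=O)OC(=O)c1c(Cl)cc(Cl)cc1Cl | intermediate (not isolated)
33 | tert-butyl (Z)-3-methyl-4-[(Z)-2-methylbut-2-enoyloxy]but-2-enoate | C/C=C(/C)C(=O)OC/C(C)=C\C(=O)OC(C)(C)C | intermediate
34 | (Z)-3-methyl-4-[(Z)-2-methylbut-2-enoyloxy]but-2-enoic acid | C/C=C(/C)C(=O)OC/C(C)=C\C(O)=O | intermediate
35 | (3R,4R,5R)-9-(tert-butyldimethylsilyloxy)-3-{(Z)-3-methyl-4-[(Z)-2-methylbut-2-enoyloxy]but-2-enoyloxy}eremophila-7(11),9-dien-8-one | C/C=C(/C)C(=O)OC/C(C)=C\C(=O)O[C@@H]1CCC2=C(O[Si](C)(C)C(C)(C)C)C(=O)C(=C(C)C)C[C@]2(C)[C@H]1C | intermediate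
36 | (3R,4R,5R)-9-hydroxy-3-{(Z)-3-methyl-4-[(Z)-2-methylbut-2-enoyloxy]but-2-enoyloxy}eremophila-7(11),9-dien-8-one (CNP0228871.1) | C/C=C(/C)C(=O)OC/C(C)=C\C(=O)O[C@@H]1CCC2=C(O)C(=O)C(=C(C)C)C[C@]2(C)[C@H]1C | target

**Step count**

Total: 21 steps. Longest linear sequence: 16 steps (steps 1–14, 20, 21); the side-chain acid takes 5 steps (15–19).

**Steps most likely to fail**

Step 8 (key step). The [3,3] shift onto the tetrasubstituted C5=C6 bond may be slow enough that the potassium alkoxide fragments or decomposes on heating before it rearranges. The fallback sets out from 12 and comes back at 14. Compound 12 is silylated (TMSOTf, Et3N, CH2Cl2) to the trimethylsilyl ether of 12, F3. The neutral 1,5-diene is then rearranged thermally (siloxy-Cope, o-dichlorobenzene, sealed tube, about 230 °C) to the trimethylsilyl enol ether of 14, F4. Methanolysis (K2CO3, MeOH) gives 14.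

Step 11. Chemoselectivity may be lost (borane adding to the C9=C10 enol ether or over-reducing ring B), or the two faces of C3=C4 may be poorly discriminated. The fallback sets out from 15 and comes back at 21, with C4 set by a directing group instead of by steric approach alone. Epoxidation of 15 (mCPBA, NaHCO3, CH2Cl2) anti to the C5 methyl gives the 3,4-epoxide F5. Base-induced isomerization with Et2Al(TMP) (excess, toluene, 0 °C; the ketone is held as its aluminium enolate) removes a proton from the C4 methyl, the least hindered β-position, and gives the 4-methylene-3-ol F6. Hydroxyl-directed hydrogenation (H2, [Ir(cod)(PCy3)(py)]PF6, CH2Cl2) delivers hydrogen to C4 on the face of the C3 hydroxyl and gives the 3-hydroxy-9-methoxy enone F7. Aldol addition of its dianion to acetone (LiN(i-Pr)2 2.2 equiv, THF, −78 °C) gives 21.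

Step 4. Self-dimerization of dienone 7 may outrun cycloaddition with the electron-poor sulfone. The fallback sets out from 5 and comes back at 11, using an electron-rich ethylene equivalent that pairs with the electron-poor dienone in the inverse-demand sense. Oxidation of 5 (PhI(OAc)2, MeOH) in the presence of phenyl vinyl sulfide gives the phenylthio adduct F1. Addition of vinylmagnesium bromide with CeCl3 gives the phenylthio vinyl carbinol F2. Reductive C–S cleavage with lithium 4,4′-di-tert-butylbiphenylide (THF, −78 °C, MeOH quench) gives 11.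

**Further compounds**

F1 | step 4 | rac-3,3-dimethoxy-5,6-dimethyl-7-(phenylthio)bicyclo[2.2.2]oct-5-en-2-one (sulfur-bearing carbon unspecified) | O=C1C(OC)(OC)[C@H]2CC(Sc3ccccc3)[C@@H]1C(C)=C2C
F2 | step 4 | rac-2-ethenyl-3,3-dimethoxy-5,6-dimethyl-7-(phenylthio)bicyclo[2.2.2]oct-5-en-2-ol, vinyl syn to the C5=C6 bridge | C=C[C@]1(O)C(OC)(OC)[C@H]2CC(Sc3ccccc3)[C@@H]1C(C)=C2C
F3 | step 8 | trimethylsilyl ether of 12 | C=C[C@]1(O[Si](C)(C)C)C(OC)(OC)[C@H]2CC[C@@H]1C(C)=C2C
F4 | step 8 | trimethylsilyl enol ether of 14 (C7=C8) | COC1(OC)C(O[Si](C)(C)C)=CC[C@]2(C)C(C)=CCC[C@H]12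
F5 | step 11 | 3,4-epoxide of 15, oxygen anti to the C5 methyl | O1[C@@H]2CCC3=C(OC)C(=O)CC[C@]3(C)[C@]12C
F6 | step 11 | (3R,5R)-3-hydroxy-9-methoxy-4-methylene-5-methyl-Δ9(10)-octalin-8-one | O[C@@H]1CCC2=C(OC)C(=O)CC[C@]2(C)C1=C
F7 | step 11 | (3R,4R,5R)-3-hydroxy-9-methoxy-4,5-dimethyl-Δ9(10)-octalin-8-one | O[C@@H]1CCC2=C(OC)C(=O)CC[C@]2(C)[C@H]1C
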